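The blue flask held twice the partner of the grey flask and the same starting material, yet over the first 0.56 min it lost starting material only a little faster than grey, 53.9 mM min⁻¹ against 50.7 mM min⁻¹. What I wanted to know was where the ochre flask, a repeat of grey, would stop.

| setting | grey | teal | green | blue | ochre |
|---|---|---|---|---|---|
| starting material | 300 mM | 180 mM | 900 mM | 300 mM | 300 mM |
| partner | 240 mM | 120 mM | 240 mM | 480 mM | 240 mM |
| free catalyst | 3.00 mM | 3.00 mM | 3.00 mM | 3.00 mM | 3.00 mM |
| time |  |  |  |  | 42 min |

| run | time / min | [starting material] / mM |
|---|---|---|
| grey run | 0.56 | 271.6 |
| grey run | 0.96 | 258.8 |
| grey run | 1.6 | 241.4 |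
| grey run | 2.8 | 216.3 |
| grey run | 4.8 | 184.3 |
| grey run | 8.2 | 150.4 |
| grey run | 14 | 115.5 |
| teal run | 0.56 | 164.1 |
| teal run | 0.96 | 154.2 |
| teal run | 1.6 | 142.0 |
| teal run | 2.8 | 125.1 |
| teal run | 4.8 | 105.9 |
| teal run | 8.2 | 84.7 |
| teal run | 14 | 75.8 |
| green run | 0.56 | 852.4 |
| green run | 0.96 | 827.8 |
| green run | 1.6 | 797.2 |
| green run | 2.8 | 756.3 |
| green run | 4.8 | 713.5 |
| green run | 8.2 | 683.3 |
| green run | 14 | 679.9 |
| blue run | 0.56 | 269.8 |
| blue run | 0.96 | 255.1 |
| blue run | 1.6 | 235.2 |
| blue run | 2.8 | 208.7 |
| blue run | 4.8 | 176.7 |
| blue run | 8.2 | 140.9 |
| blue run | 14 | 102.1 |

(each reading ± 0.9 mM)

- Overall: starting material + partner -> product, with free catalyst as catalyst.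
- Constant volume, constant temperature.
- The analysis sees a species whether free or bound.
- "The second partner" is partner.
- An order is taken over about fifteen percent of the charge, up and down.

* the exponent of [starting material] in the starting rate at the charge of the grey run (at the point where two percent of the starting material have become product) (one fixed amount of product, the same in the runs compared)
* the exponent of [partner] in the starting rate at the charge of the grey run (at the point where two percent of the starting material have become product)
* the teal run starts with 120 mM less of starting material and of partner than the grey run, and with no product. Compared where both hold the same amount of starting material, once fifteen percent of what the teal run was charged with has turned into product, is the teal run faster, slower or alike (within a tenth)?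
* starting material in the ochre run at 42 min, as a share of the starting material charged

I followed grey in slow motion. In the first instants it ran at the rate above, with 240 mM of partner charged. By the middle, between 2.8 min and 4.8 min, it ran at 16.0 mM min⁻¹, about a third of the opening rate, although 61.4% of the starting material remained. The end could be read from green, where partner is the limiting reagent. Over its last 5.80 min green fell by 3.40 mM, having used 220 mM of starting material against 240 mM of partner. The overall equation takes one of each, so green showed a shortfall D of 19.9 mM.

I treated this shortfall as a small correction to the partner balance, and assumed that partner leaks away in proportion to the amount present. Let S0 and R0 be the charges, S the starting material, and A the area under S − (S0 − R0) up to the last reading at time t. Partner present is then roughly that curve lowered by D, which gives D = k_L (A − D t). Green gave A = 50.2 M·s, and so a reading of 0.0357 min⁻¹ for k_L, the leak constant, the share of the partner present that is lost each minute.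

Grey gave A = 96.1 M·s, so its shortfall came to 38.1 mM, larger than green's. That put the end at 98.1 mM, and I committed to 32.7% for ochre. That figure counted no leak after grey's last reading, when by this balance 17.4 mM of partner was still present, so I took it as a lower mark for ochre.

The forecast gave exponents of 0.8 for starting material and 0.12 for partner, called teal faster, and put ochre at 26%, reasoning that “the catalyst seems to die when partner runs low”. Its figure for ochre differs from my 32.7%.

The flask gave exponents of 0.69 and 0.33, teal faster by a factor of 2.4, and ochre at 34.6%.

    free catalyst + starting material → loaded catalyst + by-product (104.4 M⁻¹ min⁻¹)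
    loaded catalyst + partner → product + free catalyst (252.6 M⁻¹ min⁻¹)
    free catalyst + by-product ⇌ catalyst-by-product complex, settled at all times (24.10 M⁻¹)
    partner → lost reagent (0.04044 min⁻¹)

That ochre value means a shortfall of 43.9 mM, more than my 38.1 mM. A fit with the true steps gave 34.8%, and a power-law fit gave 20.0%. Applied to teal, k_L gives a shortfall of 14.2 mM and a lower mark of 74.2 mM, and teal's last reading, at 14 min, stood at 75.8 mM.

The numbers in the tables are simulated with made-up constants, noise included.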